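**Plan**

- Numbering: ring A is the cyclohexene, with C1 (acyl), C2 (Ar1 = 3,4-dimethoxyphenyl), C3=C4, C5H2 and C6 (Ar2 = 4-hydroxy-3-methoxyphenyl); C7 is the ring-bound carbonyl, C8 the diketone CH, C9 the enol carbon.
- Retrosynthesis: cut C8–C9 (methyl ketone enolate plus feruloyl donor), step the acetyl group back to a C1 methyl ester, then cut C1–C7 and C6–Ar2 together.
- Enabling feature: ring A without C7 and Ar2 is 3-(3,4-dimethoxyphenyl)cyclohexa-1,4-diene, mirror-symmetric through C2 and C5; the target carries Ar2 and the acyl group cis across the former C1=C6 alkene, both trans to Ar1.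
- Forward: ring A is never closed; it is the phenyl ring of a biaryl after Birch reduction. A palladium-catalysed three-component aryl-methoxycarbonylation adds Ar2 and C7, and the chain then grows C7 → acetyl → feruloyl.
- Stereochemistry: a chiral bisphosphine picks one enantiotopic alkene, Ar1 shields its own face, and syn insertion with retentive CO migration sets C1/C6 cis; later steps enolise only the methyl side of the ketone.

Key step: step 3

Assumption: the hand of BINAP that leads to the (1S,2S,6S) series cannot be predicted with confidence for this new reaction; the enantiomer that furnishes this series, as judged from the ester of the first run, is the one used.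

**Route**

Step 1
Reactants: 1 3,4-dimethoxybiphenyl
Product: 3 3-(3,4-dimethoxyphenyl)cyclohexa-1,4-diene, via lithium 1-(3,4-dimethoxyphenyl)cyclohexa-2,5-dien-1-ide 2 (not isolated)
Conditions: Li (2.2 equiv), NH3(l)/THF, −78 °C; then solid NH4Cl, −78 °C to rt
Reagents that add atoms: none
Why: Birch reduction of a biaryl, in which the unsubstituted ring takes up two electrons, ammonia protonates the para carbon, and kinetic protonation of pentadienyl anion 2 at its central (ipso) carbon by NH4Cl should give the non-conjugated prochiral diene.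

Step 2
Reactants: 4 4-iodo-2-methoxyphenol
Product: 5 (4-iodo-2-methoxyphenoxy)tri(propan-2-yl)silane
Conditions: i-Pr3SiCl (1.2 equiv), imidazole (2.5 equiv), DMF, rt
Reagents that add atoms: chlorotri(propan-2-yl)silane, CC(C)[Si](Cl)(C(C)C)C(C)C
Why: Imidazole-promoted silylation of a phenol; the bulky silyl group is chosen to survive methanol, Grignard reagents and amide bases later on.

Step 3
Reactants: 3 3-(3,4-dimethoxyphenyl)cyclohexa-1,4-diene; 5 (4-iodo-2-methoxyphenoxy)tri(propan-2-yl)silane; 6 carbon monoxide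
Product: 7 methyl (1S,2S,6S)-2-(3,4-dimethoxyphenyl)-6-{3-methoxy-4-[tri(propan-2-yl)silyloxy]phenyl}cyclohex-3-ene-1-carboxylate
Conditions: Pd2(dba)3 (2.5 mol %), BINAP (6 mol %, its enantiomer chosen for the (1S,2S,6S) ester), AgOAc (1.2 equiv), CO (1 atm), MeOH (10 equiv), toluene, 50 °C; 3 (3 equiv)
Reagents that add atoms: carbon monoxide 6, [C-]#[O+]; methanol, CO
Why: Proposed new method: oxidative addition of 5 to the zerovalent palladium–BINAP complex and iodide abstraction by AgOAc should give a cationic arylpalladium species of divalent palladium, which inserts one alkene of 3 syn on the face away from Ar1 with Ar2 going to C6 (the carbon remote from C2) and palladium to C1; CO then takes the one free site of the chelate, the alkyl group migrates to CO with retention at C1, and methanol cleaves the acylpalladium species while acetate takes up the proton. The closest known reaction types are the three-component aryl-alkoxycarbonylation of norbornene-type alkenes, the Heck desymmetrisation of cyclohexa-1,4-dienes with cationic BINAP–palladium catalysts, and the capture by CO of alkylpalladium intermediates that carry β-hydrogens in alternating CO/alkene copolymerisation. The step closes no ring and forms C6–Ar2 and C1–C7 in one intermolecular event. C2 becomes a stereocentre through the ligand's choice of one of the two enantiotopic alkenes, C6 follows from attack anti to Ar1, and C1 follows from syn insertion and retentive migration, which leaves C7 cis to Ar2 and trans to Ar1. Two selectivities are needed: alkene insertion must come before carbonylation of the arylpalladium species (1 atm CO, excess 3, limited methanol), and CO insertion must beat β-hydride loss toward C2 (the chelating ligand leaves no cis vacancy once CO is bound); the pseudoaxial Ar1 on the mirror plane of 3 supplies the facial and regiochemical bias, and the second alkene, now flanked by C2, is left as C3=C4.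

Step 4
Reactants: 7 methyl (1S,2S,6S)-2-(3,4-dimethoxyphenyl)-6-{3-methoxy-4-[tri(propan-2-yl)silyloxy]phenyl}cyclohex-3-ene-1-carboxylate
Product: 8 (1S,2S,6S)-2-(3,4-dimethoxyphenyl)-N-methoxy-6-{3-methoxy-4-[tri(propan-2-yl)silyloxy]phenyl}-N-methylcyclohex-3-ene-1-carboxamide
Conditions: MeNH(OMe)·HCl (3 equiv), i-PrMgCl (6 equiv), THF, −20 to 0 °C
Reagents that add atoms: N,O-dimethylhydroxylamine hydrochloride, CNOC.Cl
Why: Aminolysis of the ester by Me(MeO)NMgCl made in the flask (Weinreb amide synthesis from an ester); this magnesium amide is a poor base toward the hindered C1–H, so C1, C2 and C6 should be kept.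

Step 5
Reactants: 8 (1S,2S,6S)-2-(3,4-dimethoxyphenyl)-N-methoxy-6-{3-methoxy-4-[tri(propan-2-yl)silyloxy]phenyl}-N-methylcyclohex-3-ene-1-carboxamide
Product: 10 1-[(1S,2S,6S)-2-(3,4-dimethoxyphenyl)-6-{3-methoxy-4-[tri(propan-2-yl)silyloxy]phenyl}cyclohex-3-en-1-yl]ethan-1-one, via bromomagnesium hemiaminal 9 (not isolated)
Conditions: MeMgBr (3 equiv), THF, 0 °C; aqueous work-up
Reagents that add atoms: methylmagnesium bromide, C[Mg]Br
Why: Weinreb ketone synthesis, in which the chelated tetrahedral adduct 9 lasts until work-up, so one methyl group is delivered and the ketone never meets the Grignard reagent.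

Step 6
Reactants: 11 ferulic acid
Product: 13 (E)-3-{3-methoxy-4-[tri(propan-2-yl)silyloxy]phenyl}prop-2-enoic acid, via bis-silylated ferulate 12 (not isolated)
Conditions: i-Pr3SiCl (2.4 equiv), imidazole (5 equiv), DMF, rt; then 1 M aq. HCl, THF, rt
Reagents that add atoms: chlorotri(propan-2-yl)silane, CC(C)[Si](Cl)(C(C)C)C(C)C
Why: Silylation of phenol and acid followed by selective hydrolysis of the silyl ester, which is far more labile to dilute aqueous acid than the hindered aryl silyl ether.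

Step 7
Reactants: 13 (E)-3-{3-methoxy-4-[tri(propan-2-yl)silyloxy]phenyl}prop-2-enoic acid
Product: 14 (E)-1-(1H-benzotriazol-1-yl)-3-{3-methoxy-4-[tri(propan-2-yl)silyloxy]phenyl}prop-2-en-1-one
Conditions: 1H-benzotriazole (4 equiv), SOCl2 (1.05 equiv), CH2Cl2, rt
Reagents that add atoms: 1H-benzotriazole, c1ccc2[nH]nnc2c1
Why: Activation of the acid as its N-acylbenzotriazole through the sulfinyl-bis(benzotriazole) formed from SOCl2; excess benzotriazole buffers HCl, so the aryl silyl ether and the E alkene should be untouched.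

Step 8
Reactants: 10 1-[(1S,2S,6S)-2-(3,4-dimethoxyphenyl)-6-{3-methoxy-4-[tri(propan-2-yl)silyloxy]phenyl}cyclohex-3-en-1-yl]ethan-1-one; 14 (E)-1-(1H-benzotriazol-1-yl)-3-{3-methoxy-4-[tri(propan-2-yl)silyloxy]phenyl}prop-2-en-1-one
Product: 16 (2Z,4E)-1-[(1S,2S,6S)-2-(3,4-dimethoxyphenyl)-6-{3-methoxy-4-[tri(propan-2-yl)silyloxy]phenyl}cyclohex-3-en-1-yl]-3-hydroxy-5-{3-methoxy-4-[tri(propan-2-yl)silyloxy]phenyl}penta-2,4-dien-1-one, via methyl-side lithium enolate 15 (not isolated)
Conditions: LiN(SiMe3)2 (2.5 equiv), THF, −78 °C; then 14 (1.1 equiv), −78 to −20 °C; then AcOH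
Reagents that add atoms: none
Why: Crossed Claisen-type C-acylation of a kinetic lithium enolate with an N-acylbenzotriazole; the amide base removes a methyl proton and not the hindered C1–H, and the second equivalent of base stores the product as its diketonate, so C1 should not epimerise.

Step 9
Reactants: 16 (2Z,4E)-1-[(1S,2S,6S)-2-(3,4-dimethoxyphenyl)-6-{3-methoxy-4-[tri(propan-2-yl)silyloxy]phenyl}cyclohex-3-en-1-yl]-3-hydroxy-5-{3-methoxy-4-[tri(propan-2-yl)silyloxy]phenyl}penta-2,4-dien-1-one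
Product: 17 (2Z,4E)-1-[(1S,2S,6S)-2-(3,4-dimethoxyphenyl)-6-(4-hydroxy-3-methoxyphenyl)cyclohex-3-en-1-yl]-3-hydroxy-5-(4-hydroxy-3-methoxyphenyl)penta-2,4-dien-1-one
Conditions: Bu4NF (2.4 equiv), AcOH (3 equiv), THF, 0 °C to rt
Reagents that add atoms: none
Why: Fluoride cleavage of both aryl silyl ethers, buffered with AcOH so that the base-sensitive enolised 1,3-diketone is not exposed to retro-Claisen conditions; no stereocentre is involved.

**Compound list**

1 | 3,4-dimethoxybiphenyl | COc1ccc(-c2ccccc2)cc1OC | starting material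
2 | lithium 1-(3,4-dimethoxyphenyl)cyclohexa-2,5-dien-1-ide | [Li]C1(c2ccc(OC)c(OC)c2)C=CCC=C1 | intermediate (not isolated)
3 | 3-(3,4-dimethoxyphenyl)cyclohexa-1,4-diene | COc1ccc(C2C=CCC=C2)cc1OC | intermediate
4 | 4-iodo-2-methoxyphenol | COc1cc(I)ccc1O | starting material
5 | (4-iodo-2-methoxyphenoxy)tri(propan-2-yl)silane | COc1cc(I)ccc1O[Si](C(C)C)(C(C)C)C(C)C | intermediate
6 | carbon monoxide | [C-]#[O+] | starting material
7 | methyl (1S,2S,6S)-2-(3,4-dimethoxyphenyl)-6-{3-methoxy-4-[tri(propan-2-yl)silyloxy]phenyl}cyclohex-3-ene-1-carboxylate | COC(=O)[C@@H]1[C@@H](c2ccc(OC)c(OC)c2)C=CC[C@@H]1c1ccc(O[Si](C(C)C)(C(C)C)C(C)C)c(OC)c1 | intermediate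
8 | (1S,2S,6S)-2-(3,4-dimethoxyphenyl)-N-methoxy-6-{3-methoxy-4-[tri(propan-2-yl)silyloxy]phenyl}-N-methylcyclohex-3-ene-1-carboxamide | CON(C)C(=O)[C@@H]1[C@@H](c2ccc(OC)c(OC)c2)C=CC[C@@H]1c1ccc(O[Si](C(C)C)(C(C)C)C(C)C)c(OC)c1 | intermediate
9 | bromomagnesium hemiaminal formed from 8 and MeMgBr (carbinol centre not defined) | CON(C)C(C)(O[Mg]Br)[C@@H]1[C@@H](c2ccc(OC)c(OC)c2)C=CC[C@@H]1c1ccc(O[Si](C(C)C)(C(C)C)C(C)C)c(OC)c1 | intermediate (not isolated)
10 | 1-[(1S,2S,6S)-2-(3,4-dimethoxyphenyl)-6-{3-methoxy-4-[tri(propan-2-yl)silyloxy]phenyl}cyclohex-3-en-1-yl]ethan-1-one | CC(=O)[C@@H]1[C@@H](c2ccc(OC)c(OC)c2)C=CC[C@@H]1c1ccc(O[Si](C(C)C)(C(C)C)C(C)C)c(OC)c1 | intermediate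
11 | ferulic acid, (E)-3-(4-hydroxy-3-methoxyphenyl)prop-2-enoic acid | COc1cc(/C=C/C(=O)O)ccc1O | starting material
12 | tri(propan-2-yl)silyl (E)-3-{3-methoxy-4-[tri(propan-2-yl)silyloxy]phenyl}prop-2-enoate | COc1cc(/C=C/C(=O)O[Si](C(C)C)(C(C)C)C(C)C)ccc1O[Si](C(C)C)(C(C)C)C(C)C | intermediate (not isolated)
13 | (E)-3-{3-methoxy-4-[tri(propan-2-yl)silyloxy]phenyl}prop-2-enoic acid | COc1cc(/C=C/C(=O)O)ccc1O[Si](C(C)C)(C(C)C)C(C)C | intermediate
14 | (E)-1-(1H-benzotriazol-1-yl)-3-{3-methoxy-4-[tri(propan-2-yl)silyloxy]phenyl}prop-2-en-1-one | COc1cc(/C=C/C(=O)n2nnc3ccccc32)ccc1O[Si](C(C)C)(C(C)C)C(C)C | intermediate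
15 | lithium 1-[(1S,2S,6S)-2-(3,4-dimethoxyphenyl)-6-{3-methoxy-4-[tri(propan-2-yl)silyloxy]phenyl}cyclohex-3-en-1-yl]ethen-1-olate | C=C(O[Li])[C@@H]1[C@@H](c2ccc(OC)c(OC)c2)C=CC[C@@H]1c1ccc(O[Si](C(C)C)(C(C)C)C(C)C)c(OC)c1 | intermediate (not isolated)
16 | (2Z,4E)-1-[(1S,2S,6S)-2-(3,4-dimethoxyphenyl)-6-{3-methoxy-4-[tri(propan-2-yl)silyloxy]phenyl}cyclohex-3-en-1-yl]-3-hydroxy-5-{3-methoxy-4-[tri(propan-2-yl)silyloxy]phenyl}penta-2,4-dien-1-one | COc1cc(/C=C/C(O)=C/C(=O)[C@@H]2[C@@H](c3ccc(OC)c(OC)c3)C=CC[C@@H]2c2ccc(O[Si](C(C)C)(C(C)C)C(C)C)c(OC)c2)ccc1O[Si](C(C)C)(C(C)C)C(C)C | intermediate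
17 | (2Z,4E)-1-[(1S,2S,6S)-2-(3,4-dimethoxyphenyl)-6-(4-hydroxy-3-methoxyphenyl)cyclohex-3-en-1-yl]-3-hydroxy-5-(4-hydroxy-3-methoxyphenyl)penta-2,4-dien-1-one | COc1cc(/C=C/C(O)=C/C(=O)[C@@H]2[C@@H](c3ccc(OC)c(OC)c3)C=CC[C@@H]2c2ccc(O)c(OC)c2)ccc1O | target

**Step count and risks**

Total step count: 9. Longest linear sequence: 6 steps (steps 1, 3, 4, 5, 8, 9); steps 2 and 6–7 are side branches.

Steps most likely to fail:

1. Step 3. The arylpalladium intermediate may be carbonylated before it inserts the alkene, which would lead to simple methoxycarbonylation of the iodide or to aryl ketones. The alkylpalladium intermediate may lose the syn β-hydrogen at C2 before CO is captured, giving Heck-type and chain-walked products. Discrimination of the two enantiotopic alkenes may also be poor. The fallback uses known reaction types only; it sets out from aryl iodide 5 and comes back at ester 7.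
   - Wittig methylenation of 3,4-dimethoxycinnamaldehyde (Ph3P=CH2, THF) gives (E)-1-(3,4-dimethoxyphenyl)buta-1,3-diene F1.
   - An endo-selective Diels–Alder reaction of this diene with 3-acryloyl-1,3-oxazolidin-2-one is catalysed by the Cu(SbF6)2 complex of a tert-butyl-bis(oxazoline) (divalent copper, ligand hand chosen for the 2S series). It should give 3-[(1R,2S)-2-(3,4-dimethoxyphenyl)cyclohex-3-ene-1-carbonyl]-1,3-oxazolidin-2-one F2.
   - NaOMe in MeOH cleaves the imide and equilibrates C1, which should favour the trans ester methyl (1S,2S)-2-(3,4-dimethoxyphenyl)cyclohex-3-ene-1-carboxylate F3.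
   - Aminolysis with quinolin-8-amine and AlMe3 in toluene gives (1S,2S)-2-(3,4-dimethoxyphenyl)-N-(quinolin-8-yl)cyclohex-3-ene-1-carboxamide F4.
   - Quinoline-directed β-C–H arylation with 5 (Pd(OAc)2, AgOAc, toluene, 110 °C) proceeds through a cis-fused five-membered palladacycle. It therefore places Ar2 on the C6 methylene cis to the amide and trans to Ar1, giving (1S,2S,6S)-2-(3,4-dimethoxyphenyl)-6-{3-methoxy-4-[tri(propan-2-yl)silyloxy]phenyl}-N-(quinolin-8-yl)cyclohex-3-ene-1-carboxamide F5.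
   - Ni(tmhd)2-catalysed methanolysis of the quinolinyl amide in MeOH at 100 °C then returns ester 7 under neutral conditions.

2. Step 8. The enolate may be acylated on oxygen or add in conjugate fashion to the cinnamoyl donor, and proton transfer from the product may stall conversion. The fallback replaces acylation by aldol addition and oxidation; it sets out from ketone 10 and comes back at diketone 16.
   - Lithium enolate 15 is added at −78 °C to (E)-3-{3-methoxy-4-[tri(propan-2-yl)silyloxy]phenyl}prop-2-enal F6, made from 4-hydroxy-3-methoxycinnamaldehyde with i-Pr3SiCl and imidazole.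
   - This 1,2-addition gives (E)-1-[(1S,2S,6S)-2-(3,4-dimethoxyphenyl)-6-{3-methoxy-4-[tri(propan-2-yl)silyloxy]phenyl}cyclohex-3-en-1-yl]-3-hydroxy-5-{3-methoxy-4-[tri(propan-2-yl)silyloxy]phenyl}pent-4-en-1-one F7 as a mixture of carbinol epimers.
   - Dess–Martin oxidation of this β-hydroxy ketone gives 16.

3. Step 4. Aminolysis of an ester flanked by two aryl-bearing carbons may be sluggish, and forcing it may epimerise C1. The fallback sets out from ester 7 and comes back at ketone 10, bypassing 8 and 9.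
   - Petasis methylenation (Cp2TiMe2, toluene, 70 °C) turns the ester carbonyl into the methyl enol ether 1-[(1S,2S,6S)-2-(3,4-dimethoxyphenyl)-6-{3-methoxy-4-[tri(propan-2-yl)silyloxy]phenyl}cyclohex-3-en-1-yl]-1-methoxyethene F8.
   - Dilute aqueous HCl in THF hydrolyses it to 10 without involving the C1–H.

**Further compounds**

F1 | step 3 | (E)-1-(3,4-dimethoxyphenyl)buta-1,3-diene | COc1ccc(/C=C/C=C)cc1OC
F2 | step 3 | 3-[(1R,2S)-2-(3,4-dimethoxyphenyl)cyclohex-3-ene-1-carbonyl]-1,3-oxazolidin-2-one | O=C1OCCN1C(=O)[C@H]1[C@@H](c2ccc(OC)c(OC)c2)C=CCC1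
F3 | step 3 | methyl (1S,2S)-2-(3,4-dimethoxyphenyl)cyclohex-3-ene-1-carboxylate | COC(=O)[C@@H]1[C@@H](c2ccc(OC)c(OC)c2)C=CCC1
F4 | step 3 | (1S,2S)-2-(3,4-dimethoxyphenyl)-N-(quinolin-8-yl)cyclohex-3-ene-1-carboxamide | O=C(Nc1cccc2cccnc12)[C@@H]1[C@@H](c2ccc(OC)c(OC)c2)C=CCC1
F5 | step 3 | (1S,2S,6S)-2-(3,4-dimethoxyphenyl)-6-{3-methoxy-4-[tri(propan-2-yl)silyloxy]phenyl}-N-(quinolin-8-yl)cyclohex-3-ene-1-carboxamide | O=C(Nc1cccc2cccnc12)[C@@H]1[C@@H](c2ccc(OC)c(OC)c2)C=CC[C@@H]1c1ccc(O[Si](C(C)C)(C(C)C)C(C)C)c(OC)c1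
F6 | step 8 | (E)-3-{3-methoxy-4-[tri(propan-2-yl)silyloxy]phenyl}prop-2-enal | COc1cc(/C=C/C=O)ccc1O[Si](C(C)C)(C(C)C)C(C)C
F7 | step 8 | (E)-1-[(1S,2S,6S)-2-(3,4-dimethoxyphenyl)-6-{3-methoxy-4-[tri(propan-2-yl)silyloxy]phenyl}cyclohex-3-en-1-yl]-3-hydroxy-5-{3-methoxy-4-[tri(propan-2-yl)silyloxy]phenyl}pent-4-en-1-one (both carbinol epimers) | COc1cc(/C=C/C(O)CC(=O)[C@@H]2[C@@H](c3ccc(OC)c(OC)c3)C=CC[C@@H]2c2ccc(O[Si](C(C)C)(C(C)C)C(C)C)c(OC)c2)ccc1O[Si](C(C)C)(C(C)C)C(C)C
F8 | step 4 | 1-[(1S,2S,6S)-2-(3,4-dimethoxyphenyl)-6-{3-methoxy-4-[tri(propan-2-yl)silyloxy]phenyl}cyclohex-3-en-1-yl]-1-methoxyethene | C=C(OC)[C@@H]1[C@@H](c2ccc(OC)c(OC)c2)C=CC[C@@H]1c1ccc(O[Si](C(C)C)(C(C)C)C(C)C)c(OC)c1
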